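The amounts of X, Q and Z always add up to the X charged, so I began from how that sum divides.

X 0.10 M; E 0.45 mM; time 20 min

    X + L ⇌ Q + L, rate k1*[X]*[L] forward; the back reaction follows from the equilibrium constant (K1 = 0.16, k1 = 6.4 L mol⁻¹ s⁻¹)
    Q + L ⇌ Z + L, rate k2*[L]*[Q] forward; the back reaction follows from the equilibrium constant (K2 = 0.55, k2 = 20 L mol⁻¹ s⁻¹)
    Z ⇌ X (k3 = 0.0054 s⁻¹)
    E ⇌ L (K4 = 2.8, k4 = 0.0018 s⁻¹)
    L → D (k5 = 1.5 × 10⁻⁵ s⁻¹)

* the state of affairs at 20 min: stopped, and by what, or still going (it is still moving / all of X has reacted / forward and back rates have come level / no working catalyst is left)
* how much of the X has reacted by 20 min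
* how much Q there is at 20 min, in percent of the X charged

- the reaction counts as stopped when no species that holds the X changes by six tenths of a point or more over the second half of the time
- run time (flask): 20 min

The steps among X, Q and Z form a closed round. When each stands level, Q/X is 0.16 and Z/Q is 0.55. Let x be the part of the charge that is then X:

x = 1 / (1 + 0.16 + 0.0880) = 80.1%

I called x the balance share, the part of the charged X that stands as X once the round stands level. It gave me:

conversion = 1 − x = 19.9%

Q = 0.16 × x = 12.8%

Was the round level by the end? My bench rule says a reversible change is over after 5 relaxation half-lives. E and L relax with a half-life of 4.73 min, towards 0.332 mM of L. At that level, the conversion of X to Q, pseudo-first-order in X, relaxes faster than Z and X do, 0.751 min against 1.97 min.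

But L starts from none, so the comparison drifts. With L half way to its level, the first figure doubles to 1.50 min, still the shorter. So I waited one half-life of E, then 5 of Z and X:

wait = 14.6 min; run / wait = 1.37

My rule stops promising level rates where this ratio falls to 1. The catalyst itself got 4.23 half-lives, fewer than 5. But the stopping test counts the species that hold the X, so I expected level rates.

The forecast said forward and back rates have come level, with conversion 19.9% (19.5% to 20.3%) and Q 12.8% (12.4% to 13.1%): “equilibrium is effectively reached well before”.

The flask's state at the end was this: forward and back rates have come level, at conversion 19.9% and Q 12.8%. Over the second half, no share of X, Q or Z moved by more than 0.25 percentage points, while L still rose from 56.4% to 69.0% of the catalyst. The balance share puts 0.0801 M of X in this flask, and 80% of the charge was left. A neighbour flask charged with 0.40 M of X has 0.320 M by the same share, and it kept 80% of its charge.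

The numbers were drawn at random within sensible limits.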